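Remark on the chemistry: the (S)-configured amine in step 4 is assigned from the usual shielding model of diarylprolinol silyl ether catalysis and is not proven for this alkyne; if the annulation followed the opposite sense, the (R)-amine would be used with nothing else changed.

Abbreviations: TBS = tert-butyldimethylsilyl, TBSO = tert-butyldimethylsilyloxy.

## Analysis of the target

Compound 12 is a 2,3,4-trisubstituted oxolane (O1, C2, C3, C4, C5). C2 carries a 4-hydroxy-3-methoxyphenyl group, C3 an oxymethyl arm esterified with octadecanoic acid, C4 a 4-hydroxy-3-methoxybenzyl group, and C5 is an unsubstituted CH2. The three contiguous stereocentres are 2S, 3R, 4R: the C2 aryl group is trans to the C3 arm and the C3 arm is cis to the C4 benzyl group, which is the lariciresinol pattern. The sensitive groups are the two free guaiacyl phenols (oxidation, competing acylation), the primary ester (bases, nucleophiles) and the C2–O1 bond. That bond is benzylic and para to a phenol, so acid can open it to a stabilised cation (epimerisation at C2 or capture by the second arene), and palladium with hydrogen can cleave it. The synthesis is hard because the 3,4-cis relation is the less stable one and cannot be reached by equilibration, because the absolute configuration has to be created from achiral C6–C3 building blocks, and because the fatty acyl group must end on the primary hydroxyl only. The strategy rests on reading the skeleton as two C6–C3 units. C2(aryl)–C3–oxymethyl carbon is the β-carbon, α-carbon and formyl carbon of coniferaldehyde (1), and O1–C5–C4–benzylic carbon–aryl is the oxygen and the three carbons of a 3-arylprop-2-yn-1-ol (6 in protected form). Joining the two through O1–C2 and C3–C4 gives the whole skeleton and leaves C4 as an alkene carbon from which the last stereocentre can be set.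

## Retrosynthetic reasoning

12 to 11 (two O–Si bonds). The phenols are carried as silyl ethers and unmasked last. Free phenols would neutralise the iminium ion of the key step, would be acylated in competition with the primary hydroxyl, and would make C2–O1 easier to cleave during hydrogenation. Silyl ethers are preferred to benzyl ethers because they survive hydrogenation, so the phenols are never free while palladium and hydrogen are present. The forward step has to remove two aryl silyl ethers without touching the ester.

11 to 10 (the C4–H bond and one benzylic C–H bond). C4 is traced back to an sp2 carbon of an exocyclic benzylidene. It is the one centre that an alkyne-based ring closure cannot set, and the cis relation to the C3 arm can be reached kinetically by adding hydrogen to the alkene face that the arm leaves open. The forward step needs syn addition from that face, no migration of the double bond, and no cleavage of C2–O1.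

10 to 8 and 9 (the ester C–O bond). The acyl group is attached to the only free hydroxyl of 8, so no selectivity problem arises. Acylating before the hydrogenation makes the C3 arm larger and removes a hydroxyl that could bind to the metal surface and deliver hydrogen from the wrong face.

8 to 7 (the carbinol C–H bond). The arm is taken back to a formyl group because an aldehyde is what amine catalysis produces. Aldehyde 7 is not isolated: its C3–H is α to the formyl group and allylic, so the double bond can move into conjugation and erase C3. The forward hydride reduction is therefore run in the same flask.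

7 to 2 and 6 (O1–C2 and C3–C4). Cutting these two bonds splits the ring into two halves of equal size, each one or two steps from a purchasable arene. Both bonds are made at the two reactive positions of an enal, the electrophilic β-carbon and, after addition, the nucleophilic α-carbon. One chiral secondary amine can therefore control C2 and C3 while a palladium co-catalyst activates the alkyne of 6. Cuts at C2–C3 or C4–C5 would separate the aryl carbinol from the rest and would need a preformed stereocentre. The forward reaction has to make a weak oxygen nucleophile add 1,4, close the ring in the five-membered mode, place the formyl group trans to the C2 aryl group, and leave the double bond exocyclic.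

6 to 4 and 5, and 4 to 3 (the aryl–alkynyl bond and one O–Si bond). The sp2–sp bond is the obvious cut of an arylalkyne. The phenol of 3 is silylated first, so that the coupling product has a single free hydroxyl, the one needed as nucleophile in the key step.

2 to 1 (one O–Si bond). Silylation of 1 gives the enal in the form that tolerates iminium catalysis.

## Alternatives that were turned down

Alternative 1: The ring is disconnected at C2–C3 and at the bond from C4 to the benzylic carbon, with a butenolide as the central piece and O1–C2 left for later. In the forward key step the 2-lithio derivative of dithiane A2 adds to the β-carbon of the menthyloxy butenolide A1 anti to the alkoxy group, and the lactone enolate is trapped by aldehyde A3 to give lactone A4. In its favour, conjugate addition–aldol sequences on such butenolides are dependable, the auxiliary fixes the absolute configuration with little doubt, and the trans lactone corresponds to the cis 3,4-relation of the oxolane once the ring is switched. On these two points it is stronger than the chosen route, which sets C4 by a late hydrogenation and relies on a catalyst model. Against it, A4 is far from 12. It still needs desulfurisation, reduction of lactone and acetal, an acid-mediated closure of the oxolane at the benzylic carbinol, selective acylation and debenzylation. The acid closure sets C2 only thermodynamically, under conditions in which the electron-rich benzylic cation can also be captured by the second arene. One of the three stereocentres made in the key step is thrown away, and auxiliary and sulfur are used stoichiometrically. The chosen strategy offers catalytic asymmetric induction, formation of O1–C2 under non-acidic conditions with C2 set kinetically, and about half as many operations after the key step.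

Alternative 2: The ring is disconnected at O1–C2 and C4–C5, with C5 coming from formaldehyde A6 and the C2–C4 bond stored in cyclopropane A5. In the forward key step a scandium Lewis acid opens A5 to a benzylic cation and a metal enolate, the oxygen of A6 bonds to C2, and the enolate carbon closes on the oxocarbenium carbon to give oxolane A7. In its favour, the step is a convergent formal cycloaddition, the stearate is already in place, and C5 comes from the cheapest one-carbon unit. On convergence it is at least equal to the chosen route. Against it, a cyclopropane with a single aroyl acceptor is weakly activated, and monomeric A6 is awkward to handle. Opening through a free benzylic cation gives up the stereochemical information at C2, so the enantiopurity rests on C3 alone, and an enantiopure A5 is a synthesis problem of its own. The decisive point is that A7 has the C4 substituent trans to the C3 arm, the stable arrangement next to a ketone, while 12 needs cis. A contra-thermodynamic epimerisation would be required, followed by deoxygenation of an aryl ketone beside a benzylic ether. The chosen strategy keeps C4 as an alkene carbon, so the cis relation is created kinetically and is not worked against.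

Alternative 3: The ring is disconnected at C3–C4 by a radical cyclisation of the epoxy cinnamyl ether A8. In the forward key step a single-electron reductant based on trivalent titanium opens the epoxide to a radical at C3, which adds in the 5-exo mode to the cinnamyl double bond; the benzylic radical is then reduced and protonated to give the protected lariciresinol A9. In its favour, C4 is obtained saturated, with the 2,3-trans-3,4-cis arrangement expected from the chair-like transition state of such closures. Both epoxide epimers converge, no hydrogenation is run near the benzylic ether, and the primary hydroxyl is free for acylation. The ring closure is close to established lignan chemistry, so on the certainty of the key step this alternative is stronger than the chosen route. Against it, the absolute configuration is not created in the key step but has to be installed in the benzylic ether centre of A8 beforehand by a separate asymmetric step or a resolution. The ether would be made by alkylating an epoxy alkoxide, which can rearrange. More than two equivalents of the titanium reagent are consumed, the cis preference at C4 of such radical closures is usually moderate, and the sequence is longer. The chosen strategy makes O1–C2 and C3–C4 in one catalytic asymmetric step from two fragments that are each at most two steps from purchasable material, and it leaves C4 open to a separate stereo-defining step.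

Key step: step 4

## Route

Step 1
Reactants: 1 coniferaldehyde, (E)-3-(4-hydroxy-3-methoxyphenyl)prop-2-enal
Product: 2 (E)-3-[4-(TBSO)-3-methoxyphenyl]prop-2-enal
Conditions: TBSCl, imidazole, DMF, rt
Reagents that add atoms: tert-butyldimethylsilyl chloride (TBSCl), CC(C)(C)[Si](C)(C)Cl
Why: Silyl ether formation at a phenol with a silyl chloride and imidazole; the enal is untouched, and masking the phenol keeps it from quenching the iminium ion in step 4 and from being acylated in step 5.

Step 2
Reactants: 3 4-iodo-2-methoxyphenol
Product: 4 tert-butyl(4-iodo-2-methoxyphenoxy)dimethylsilane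
Conditions: TBSCl, imidazole, DMF, rt
Reagents that add atoms: tert-butyldimethylsilyl chloride (TBSCl), CC(C)(C)[Si](C)(C)Cl
Why: The same phenol silylation; protecting before the coupling means that the coupling product has one free hydroxyl only.

Step 3
Reactants: 4 tert-butyl(4-iodo-2-methoxyphenoxy)dimethylsilane; 5 propargyl alcohol (prop-2-yn-1-ol)
Product: 6 3-[4-(TBSO)-3-methoxyphenyl]prop-2-yn-1-ol
Conditions: PdCl2(PPh3)2 (2 mol %), CuI (4 mol %), Et3N, THF, rt, degassed
Reagents that add atoms: none
Why: Sonogashira coupling of an aryl iodide with a terminal alkyne; aryl iodides couple at room temperature, the primary hydroxyl is tolerated, and exclusion of air suppresses oxidative dimerisation of the alkyne.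

Step 4
Reactants: 2 (E)-3-[4-(TBSO)-3-methoxyphenyl]prop-2-enal; 6 3-[4-(TBSO)-3-methoxyphenyl]prop-2-yn-1-ol
Product: 8 [(2S,3R,4E)-2-[4-(TBSO)-3-methoxyphenyl]-4-{[4-(TBSO)-3-methoxyphenyl]methylidene}oxolan-3-yl]methanol, via benzylideneoxolane carbaldehyde 7 (not isolated)
Conditions: (S)-α,α-diphenylprolinol trimethylsilyl ether (20 mol %), Pd(PPh3)4 (5 mol %), PhCO2H (20 mol %), THF, rt; then MeOH, NaBH4, 0 °C
Reagents that add atoms: none
Why: Proposed new method: the amine and 2 form an E-iminium ion, the hydroxyl of 6 adds reversibly to its β-carbon (oxa-Michael addition, O1–C2), and the enamine so formed attacks the proximal carbon of the palladium-bound alkyne anti to the metal (C3–C4), after which protonation of the alkenyl–palladium bond and hydrolysis release 7 and both catalysts; zerovalent palladium from Pd(PPh3)4 is taken to activate the alkyne as it does with propargyl alcohol itself. The closest known reaction type is the amine/palladium co-catalysed dynamic kinetic asymmetric oxa-Michael/carbocyclisation of enals with terminal propargylic alcohols, and what is new is the aryl-capped internal alkyne and the interception of the non-conjugated aldehyde. The oxolane is the only ring closed and it closes 5-exo-dig, the short O–CH2 tether favouring the five-membered mode over 6-endo attack at the aryl-bearing carbon. C3 is controlled by the catalyst, because the carbon–carbon bond forms on the enamine face away from the diphenyl(silyloxy)methyl group. C2 is controlled under Curtin–Hammett conditions: the two oxa-Michael epimers interconvert by retro-addition, and only the 2S epimer, which is also the one favoured by alkoxide delivery to the unshielded Si face of the iminium β-carbon, can cyclise on that enamine face with its aryl group trans to the developing formyl-bearing centre. Anti carbopalladation and protonation with retention should give the E-benzylidene, although either geometry would serve because the benzylic carbon ends as CH2. The step needs 1,4-addition and not acetal formation, which is reversible and unproductive, and it needs the double bond to stay exocyclic: NaBH4 is added as soon as 2 is consumed, so that 7 is reduced to 8 before the doubly activated C3–H allows migration into conjugation. The silyl ethers keep the phenols from acting as competing nucleophiles and from neutralising the iminium ion as a quinone methide.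

Step 5
Reactants: 8 [(2S,3R,4E)-2-[4-(TBSO)-3-methoxyphenyl]-4-{[4-(TBSO)-3-methoxyphenyl]methylidene}oxolan-3-yl]methanol; 9 stearoyl chloride (octadecanoyl chloride)
Product: 10 [(2S,3R,4E)-2-[4-(TBSO)-3-methoxyphenyl]-4-{[4-(TBSO)-3-methoxyphenyl]methylidene}oxolan-3-yl]methyl octadecanoate
Conditions: Et3N, DMAP (cat.), CH2Cl2, 0 °C to rt
Reagents that add atoms: none
Why: Esterification of a primary alcohol with an acid chloride under nucleophilic catalysis by DMAP; the phenols are masked, so the ester can form only on the C3 arm, and the mild base does not affect C2 or C3.

Step 6
Reactants: 10 [(2S,3R,4E)-2-[4-(TBSO)-3-methoxyphenyl]-4-{[4-(TBSO)-3-methoxyphenyl]methylidene}oxolan-3-yl]methyl octadecanoate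
Product: 11 [(2S,3R,4R)-2-[4-(TBSO)-3-methoxyphenyl]-4-{[4-(TBSO)-3-methoxyphenyl]methyl}oxolan-3-yl]methyl octadecanoate
Conditions: H2 (1 atm), Pd/C (palladium on carbon, 10 wt %), EtOAc, rt
Reagents that add atoms: none
Why: Heterogeneous catalytic hydrogenation of a trisubstituted styrene-type alkene; allylic strain with the benzylidene aryl group turns the C3 acyloxymethyl arm out of the alkene plane so that it covers one face, hydrogen is delivered syn from the other face, and the new C4–H bond lies trans to the arm, which puts the benzyl group cis to it (4R). Neutral ethyl acetate at one atmosphere should leave the benzylic C2–O1 bond, the ester and the aryl silyl ethers intact, and either alkene geometry leads to the same C4 configuration.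

Step 7
Reactants: 11 [(2S,3R,4R)-2-[4-(TBSO)-3-methoxyphenyl]-4-{[4-(TBSO)-3-methoxyphenyl]methyl}oxolan-3-yl]methyl octadecanoate
Product: 12 [(2S,3R,4R)-2-(4-hydroxy-3-methoxyphenyl)-4-[(4-hydroxy-3-methoxyphenyl)methyl]oxolan-3-yl]methyl octadecanoate
Conditions: Bu4NF (TBAF), AcOH, THF, 0 °C
Reagents that add atoms: none
Why: Fluoride-mediated cleavage of aryl silyl ethers, which are much more labile than the ester; acetic acid protonates the phenoxides as they form, so the stearate should be neither hydrolysed nor transferred, and no stereocentre is touched.

## Compound list

1 | coniferaldehyde, (E)-3-(4-hydroxy-3-methoxyphenyl)prop-2-enal | COc1cc(/C=C/C=O)ccc1O | starting material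
2 | (E)-3-[4-(tert-butyldimethylsilyloxy)-3-methoxyphenyl]prop-2-enal | COc1cc(/C=C/C=O)ccc1O[Si](C)(C)C(C)(C)C | intermediate
3 | 4-iodo-2-methoxyphenol | COc1cc(I)ccc1O | starting material
4 | tert-butyl(4-iodo-2-methoxyphenoxy)dimethylsilane | COc1cc(I)ccc1O[Si](C)(C)C(C)(C)C | intermediate
5 | propargyl alcohol, prop-2-yn-1-ol | C#CCO | starting material
6 | 3-[4-(tert-butyldimethylsilyloxy)-3-methoxyphenyl]prop-2-yn-1-ol | COc1cc(C#CCO)ccc1O[Si](C)(C)C(C)(C)C | intermediate
7 | (2S,3S,4E)-2-[4-(tert-butyldimethylsilyloxy)-3-methoxyphenyl]-4-{[4-(tert-butyldimethylsilyloxy)-3-methoxyphenyl]methylidene}oxolane-3-carbaldehyde | O=C[C@H]1/C(=C\c2ccc(O[Si](C)(C)C(C)(C)C)c(OC)c2)CO[C@@H]1c1ccc(O[Si](C)(C)C(C)(C)C)c(OC)c1 | intermediate (not isolated)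
8 | [(2S,3R,4E)-2-[4-(tert-butyldimethylsilyloxy)-3-methoxyphenyl]-4-{[4-(tert-butyldimethylsilyloxy)-3-methoxyphenyl]methylidene}oxolan-3-yl]methanol | OC[C@H]1/C(=C\c2ccc(O[Si](C)(C)C(C)(C)C)c(OC)c2)CO[C@@H]1c1ccc(O[Si](C)(C)C(C)(C)C)c(OC)c1 | intermediate
9 | stearoyl chloride, octadecanoyl chloride | CCCCCCCCCCCCCCCCCC(Cl)=O | starting material
10 | [(2S,3R,4E)-2-[4-(tert-butyldimethylsilyloxy)-3-methoxyphenyl]-4-{[4-(tert-butyldimethylsilyloxy)-3-methoxyphenyl]methylidene}oxolan-3-yl]methyl octadecanoate | CCCCCCCCCCCCCCCCCC(=O)OC[C@H]1/C(=C\c2ccc(O[Si](C)(C)C(C)(C)C)c(OC)c2)CO[C@@H]1c1ccc(O[Si](C)(C)C(C)(C)C)c(OC)c1 | intermediate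
11 | [(2S,3R,4R)-2-[4-(tert-butyldimethylsilyloxy)-3-methoxyphenyl]-4-{[4-(tert-butyldimethylsilyloxy)-3-methoxyphenyl]methyl}oxolan-3-yl]methyl octadecanoate | CCCCCCCCCCCCCCCCCC(=O)OC[C@H]1[C@@H](Cc2ccc(O[Si](C)(C)C(C)(C)C)c(OC)c2)CO[C@@H]1c1ccc(O[Si](C)(C)C(C)(C)C)c(OC)c1 | intermediate
12 | [(2S,3R,4R)-2-(4-hydroxy-3-methoxyphenyl)-4-[(4-hydroxy-3-methoxyphenyl)methyl]oxolan-3-yl]methyl octadecanoate | CCCCCCCCCCCCCCCCCC(=O)OC[C@H]1[C@@H](Cc2ccc(O)c(OC)c2)CO[C@@H]1c1ccc(O)c(OC)c1 | target

## Step count and least certain steps

Total step count: 7. Longest linear sequence: 6 steps (steps 2 to 7, from 3 through 4, 6, 8, 10 and 11 to 12).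

Step 4 (key step, proposed new method). Three things are most likely to go wrong. The enamine may add too slowly to the disubstituted, electron-rich alkyne, so that retro-oxa-Michael addition simply returns 2 and 6. The ring may close in the 6-endo sense at the aryl-bearing alkyne carbon, which the donor arene makes the more electrophilic position. The double bond may migrate into conjugation before the hydride quench, with loss of C3. The sense and level of asymmetric induction are also untested for this alkyne.

The fallback sets out from 2 and 5 and rejoins the route at 11. Enal 2 and propargyl alcohol 5 are annulated under the same amine and Pd(PPh3)4 co-catalysis, the pairing for which this reaction type is established, and the mixture is treated with NaBH4 as in the main route. This should give, by way of (2S,3S)-2-[4-(TBSO)-3-methoxyphenyl]-4-methylideneoxolane-3-carbaldehyde F1, the carbinol [(2S,3R)-2-[4-(TBSO)-3-methoxyphenyl]-4-methylideneoxolan-3-yl]methanol F2. Acylation with 9 (Et3N, DMAP, CH2Cl2) gives the stearate [(2S,3R)-2-[4-(TBSO)-3-methoxyphenyl]-4-methylideneoxolan-3-yl]methyl octadecanoate F3. Hydroboration of F3 with 9-borabicyclo[3.3.1]nonane in THF places boron on the exocyclic CH2 and hydrogen on C4 from the face opposite the C3 arm. The resulting B-alkyl borane [(2S,3R,4R)-4-[(9-borabicyclo[3.3.1]nonan-9-yl)methyl]-2-[4-(TBSO)-3-methoxyphenyl]oxolan-3-yl]methyl octadecanoate F4 is not isolated. B-alkyl Suzuki–Miyaura coupling with aryl iodide 4 (PdCl2(dppf), dppf being 1,1'-bis(diphenylphosphino)ferrocene, K3PO4, THF/DMF/H2O, rt) gives 11. Steps 5 and 6 are bypassed, C4 is set by hydroboration and not by hydrogenation, and the sequence is no longer than the main route.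

Step 6. Three processes are the likely failures. The double bond may migrate into the ring on the palladium surface before hydrogen is added, which would scramble C3 or C4. The benzylic C2–O1 bond may be hydrogenolysed on prolonged contact with the catalyst if the lipophilic ester reacts slowly. The two alkene faces may be discriminated too weakly, because the C2 aryl group sits on the face that must be attacked.

The fallback sets out from 8 and rejoins the route at 11, and it moves the stereo-defining reduction to the carbinol stage. The free 3-hydroxymethyl-4-benzylideneoxolane is the substrate type closest to the established hydrogenations that lead to the 3,4-cis lignan skeleton. Hydrogenation of 8 (H2, Pd/C, EtOAc, rt) should give [(2S,3R,4R)-2-[4-(TBSO)-3-methoxyphenyl]-4-{[4-(TBSO)-3-methoxyphenyl]methyl}oxolan-3-yl]methanol F5. Acylation of F5 with 9 (Et3N, DMAP, CH2Cl2) then gives 11.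

Step 7. The likely failure is loss or transfer of the stearoyl group, by attack of fluoride-generated phenoxide or adventitious hydroxide on the ester before the buffer intervenes.

The fallback sets out from 11 and rejoins the route at 12, and it replaces chemoselective deprotection by chemoselective acylation. Methanolysis of 11 (K2CO3, MeOH, rt) removes both aryl silyl ethers and the ester and should give (+)-lariciresinol F6. Lipase B from Candida antarctica (immobilised) with vinyl stearate in tert-butyl methyl ether at 45 °C then acylates the primary aliphatic hydroxyl of F6 and leaves the phenols free, as is usual for such lipases with phenolic alcohols, to give 12.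

## Further compounds

F1 | step 4 | (2S,3S)-2-[4-(tert-butyldimethylsilyloxy)-3-methoxyphenyl]-4-methylideneoxolane-3-carbaldehyde | O=C[C@H]1C(=C)CO[C@@H]1c1ccc(O[Si](C)(C)C(C)(C)C)c(OC)c1
F2 | step 4 | [(2S,3R)-2-[4-(tert-butyldimethylsilyloxy)-3-methoxyphenyl]-4-methylideneoxolan-3-yl]methanol | OC[C@H]1C(=C)CO[C@@H]1c1ccc(O[Si](C)(C)C(C)(C)C)c(OC)c1
F3 | step 4 | [(2S,3R)-2-[4-(tert-butyldimethylsilyloxy)-3-methoxyphenyl]-4-methylideneoxolan-3-yl]methyl octadecanoate | CCCCCCCCCCCCCCCCCC(=O)OC[C@H]1C(=C)CO[C@@H]1c1ccc(O[Si](C)(C)C(C)(C)C)c(OC)c1
F4 | step 4 | [(2S,3R,4R)-4-[(9-borabicyclo[3.3.1]nonan-9-yl)methyl]-2-[4-(tert-butyldimethylsilyloxy)-3-methoxyphenyl]oxolan-3-yl]methyl octadecanoate | CCCCCCCCCCCCCCCCCC(=O)OC[C@H]1[C@@H](CB2C3CCCC2CCC3)CO[C@@H]1c1ccc(O[Si](C)(C)C(C)(C)C)c(OC)c1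
F5 | step 6 | [(2S,3R,4R)-2-[4-(tert-butyldimethylsilyloxy)-3-methoxyphenyl]-4-{[4-(tert-butyldimethylsilyloxy)-3-methoxyphenyl]methyl}oxolan-3-yl]methanol | OC[C@H]1[C@@H](Cc2ccc(O[Si](C)(C)C(C)(C)C)c(OC)c2)CO[C@@H]1c1ccc(O[Si](C)(C)C(C)(C)C)c(OC)c1
F6 | step 7 | (+)-lariciresinol, 4-[(2S,3R,4R)-4-[(4-hydroxy-3-methoxyphenyl)methyl]-3-(hydroxymethyl)oxolan-2-yl]-2-methoxyphenol | OC[C@H]1[C@@H](Cc2ccc(O)c(OC)c2)CO[C@@H]1c1ccc(O)c(OC)c1
A1 | alternative 1 | (5R)-5-{[(1R,2S,5R)-5-methyl-2-(propan-2-yl)cyclohexyl]oxy}furan-2(5H)-one | O=C1C=C[C@H](O[C@@H]2C[C@H](C)CC[C@H]2C(C)C)O1
A2 | alternative 1 | 2-[4-(benzyloxy)-3-methoxyphenyl]-1,3-dithiane | COc1cc(C2SCCCS2)ccc1OCc1ccccc1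
A3 | alternative 1 | 4-(benzyloxy)-3-methoxybenzaldehyde | COc1cc(C=O)ccc1OCc1ccccc1
A4 | alternative 1 | 3,4-trans-4,5-trans 3-{[4-(benzyloxy)-3-methoxyphenyl](hydroxy)methyl}-4-{2-[4-(benzyloxy)-3-methoxyphenyl]-1,3-dithian-2-yl}-5-(menthyloxy)oxolan-2-one, carbinol centre unassigned | O=C1[C@H](C(O)c2ccc(OCc3ccccc3)c(OC)c2)[C@@H](C2(SCCCS2)c2ccc(OCc3ccccc3)c(OC)c2)[C@H](O[C@@H]2C[C@H](C)CC[C@H]2C(C)C)O1
A5 | alternative 2 | {2-[4-(tert-butyldimethylsilyloxy)-3-methoxybenzoyl]-3-[4-(tert-butyldimethylsilyloxy)-3-methoxyphenyl]cyclopropyl}methyl octadecanoate, arm trans to aryl and cis to aroyl, enantiomer as in the SMILES | CCCCCCCCCCCCCCCCCC(=O)OC[C@H]1[C@@H](C(=O)c2ccc(O[Si](C)(C)C(C)(C)C)c(OC)c2)[C@@H]1c1ccc(O[Si](C)(C)C(C)(C)C)c(OC)c1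
A6 | alternative 2 | formaldehyde | C=O
A7 | alternative 2 | all-trans [4-[4-(tert-butyldimethylsilyloxy)-3-methoxybenzoyl]-2-[4-(tert-butyldimethylsilyloxy)-3-methoxyphenyl]oxolan-3-yl]methyl octadecanoate | CCCCCCCCCCCCCCCCCC(=O)OC[C@H]1[C@H](C(=O)c2ccc(O[Si](C)(C)C(C)(C)C)c(OC)c2)CO[C@@H]1c1ccc(O[Si](C)(C)C(C)(C)C)c(OC)c1
A8 | alternative 3 | 2-{[4-(tert-butyldimethylsilyloxy)-3-methoxyphenyl]{[(2E)-3-[4-(tert-butyldimethylsilyloxy)-3-methoxyphenyl]prop-2-en-1-yl]oxy}methyl}oxirane, benzylic centre as in the SMILES, either epoxide epimer | COc1cc(/C=C/CO[C@@H](C2CO2)c2ccc(O[Si](C)(C)C(C)(C)C)c(OC)c2)ccc1O[Si](C)(C)C(C)(C)C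
A9 | alternative 3 | [(2S,3R,4R)-2-[4-(tert-butyldimethylsilyloxy)-3-methoxyphenyl]-4-{[4-(tert-butyldimethylsilyloxy)-3-methoxyphenyl]methyl}oxolan-3-yl]methanol | OC[C@H]1[C@@H](Cc2ccc(O[Si](C)(C)C(C)(C)C)c(OC)c2)CO[C@@H]1c1ccc(O[Si](C)(C)C(C)(C)C)c(OC)c1
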